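Ring B (C1, C5–C10) of the target, once the C6 ester oxygen is traced back to a C5=C6 enol ether, holds a 1,4-diene (C5=C6, C8=C9) whose sp3 carbon C10 is bonded to quaternary C1: the retron of a cis-divinylcyclopropane Cope rearrangement. One thermal step forms C1–C10, breaks C6–C8, closes the seven-membered ring and sets C1. Its precursor is the ring A cyclopentene (C1=C5, silyl ethers at C2 and C4) carrying a cis-1-methoxy-2-methyl-2-vinylcyclopropyl group at C5, assembled from a chromium carbene complex and methyl methacrylate. Ring A comes from (R)-4-silyloxycyclopentenone; directed reduction and two acylations finish the synthesis.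

Key step: step 10

Numbering and faces: daucane numbering throughout (ring A = C1–C5, ring B = C1, C5–C10; methyl on C1, oxygen on C2, C4 and C6, isopropyl on C4, methyl on C8); β is the face of the C1 methyl group, and the ring fusion is trans (H5 α) unless stated.

Assumption: step 7 is not expected to control the cyclopropane configuration; 12–14 are drawn and named as the epimer that enters the key step directly, and the C6/C8 epimer mixture is carried through steps 8–10.

Step 1
Reactants: 1 (R)-4-[(tert-butyldimethylsilyl)oxy]cyclopent-2-en-1-one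
Product: 2 (3R,4R)-4-[(tert-butyldimethylsilyl)oxy]-3-methyl-1-[(trimethylsilyl)oxy]cyclopent-1-ene
Conditions: Me2CuLi (from MeLi and CuI), Me3SiCl, Et3N, THF, −78 °C
Reagents that add atoms: methyllithium, used as Me2CuLi, C[Li]; chlorotrimethylsilane, C[Si](C)(C)Cl
Why: Gilman cuprate conjugate addition delivers methyl to C3 anti to the C4 silyloxy group and Me3SiCl traps the enolate as the regiodefined silyl enol ether, which is all that matters because the new C3 stereocenter is erased in step 2.

Step 2
Reactants: 2 silyl enol ether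
Product: 3 (R)-4-[(tert-butyldimethylsilyl)oxy]-3-methylcyclopent-2-en-1-one
Conditions: Pd(OAc)2 (10 mol %), O2 (1 atm), DMSO, rt
Reagents that add atoms: none
Why: Saegusa–Ito oxidation, in which divalent palladium forms the oxa-π-allyl species from the enol ether and β-hydride elimination returns the enone with the double bond now carrying the methyl group, while the silyloxy stereocenter is not involved.

Step 3
Reactants: 3 methyl enone
Product: 5 (R)-2-bromo-4-[(tert-butyldimethylsilyl)oxy]-3-methylcyclopent-2-en-1-one, via dibromo ketone 4 (not isolated)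
Conditions: Br2, CH2Cl2, 0 °C; then Et3N
Reagents that add atoms: bromine, BrBr
Why: Bromine addition across the enone followed by E1cB loss of HBr from the acidic α-position is the standard α-bromination of enones and leaves the silyloxy stereocenter untouched.

Step 4
Reactants: 5 bromo enone
Product: 6 (1R,4R)-2-bromo-4-[(tert-butyldimethylsilyl)oxy]-3-methyl-1-(propan-2-yl)cyclopent-2-en-1-ol
Conditions: i-PrMgCl, CeCl3, THF, −78 °C
Reagents that add atoms: isopropylmagnesium chloride, CC(C)[Mg]Cl
Why: Cerium-promoted Grignard 1,2-addition suppresses enolisation, reduction and attack on the C–Br bond, and the nucleophile enters the carbonyl face anti to the γ-silyloxy group, so the new tertiary hydroxyl (C4, β) is cis to the C2 silyl ether.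

Step 5
Reactants: 6 bromo alcohol
Product: 7 (1R,4R)-2-bromo-4-[(tert-butyldimethylsilyl)oxy]-3-methyl-1-(propan-2-yl)-1-[(triethylsilyl)oxy]cyclopent-2-ene
Conditions: Et3SiOTf, 2,6-lutidine, CH2Cl2, 0 °C
Reagents that add atoms: triethylsilyl trifluoromethanesulfonate, CC[Si](CC)(CC)OS(=O)(=O)C(F)(F)F
Why: Silyl triflate with a hindered pyridine base is the standard silylation of tertiary alcohols, and the triethylsilyl group is chosen because it can later be removed while the tert-butyldimethylsilyl ether stays.

Step 6
Reactants: 7 ring A bromide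
Product: 10 pentacarbonyl[methoxy(ring A alkenyl)carbene]chromium, via alkenyllithium 8 (not isolated), via lithium acylchromate 9 (not isolated)
Conditions: t-BuLi (2 equiv), THF, −78 °C; Cr(CO)6, −78 °C to rt; Me3OBF4, CH2Cl2, 0 °C
Reagents that add atoms: chromium hexacarbonyl, [Cr].[C-]#[O+].[C-]#[O+].[C-]#[O+].[C-]#[O+].[C-]#[O+].[C-]#[O+]; trimethyloxonium tetrafluoroborate, C[O+](C)C.F[B-](F)(F)F
Why: Fischer carbene synthesis, in which bromine–lithium exchange gives an alkenyllithium that cannot β-eliminate within the five-membered ring, this adds to a CO ligand of Cr(CO)6 and the acylmetalate is O-methylated to the zerovalent chromium carbene complex without touching a stereocenter.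

Step 7
Reactants: 10 chromium carbene complex; 11 methyl methacrylate
Product: 12 methyl (6R,8S)-cyclopropanecarboxylate: ring A alkenyl and OMe on C6, methyl and CO2Me on C8, alkenyl and ester cis
Conditions: 11 (excess), BHT (cat.), cyclohexane, 85 °C, sealed tube
Reagents that add atoms: none
Why: Carbene transfer from a Fischer carbene complex to an electron-poor alkene (CO loss, metallacyclobutane, reductive elimination) gives the donor–acceptor cyclopropane, and the acceptor alkene fixes that C7 is the CH2 group and C8 carries the methyl group, which a 2-substituted diene would leave open; the C6/C8 configuration is not controlled and need not be.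

Step 8
Reactants: 12 cyclopropane ester
Product: 13 (6R,8S)-cyclopropanecarbaldehyde (CHO on C8, cis to the ring A alkenyl group)
Conditions: i-Bu2AlH (1.1 equiv), toluene, −78 °C; aq. KNaC4H4O6
Reagents that add atoms: none
Why: Partial ester reduction, in which the aluminium hemiacetal of the neopentyl-type ester is stable at −78 °C and releases the aldehyde only on neutral tartrate work-up, which the acid-sensitive alkoxycyclopropane tolerates.

Step 9
Reactants: 13 cyclopropane aldehyde
Product: 14 ring A cyclopentene bearing the (6S,8R)-cis-1-methoxy-2-methyl-2-vinylcyclopropyl group at C5 (2β-OTBS, 4β-OTES)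
Conditions: Ph3PCH3Br, KN(SiMe3)2, THF, 0 °C to rt
Reagents that add atoms: methyltriphenylphosphonium bromide, C[P+](c1ccccc1)(c1ccccc1)c1ccccc1.[Br-]
Why: Wittig methylenation of the non-enolisable aldehyde installs C10 at or below room temperature, where the divinylcyclopropane should survive because its rearrangement must form a bond at fully substituted C1.

Step 10
Reactants: 14 divinylcyclopropane
Product: 15 (1R,2R,4R)-2β-[(tert-butyldimethylsilyl)oxy]-6-methoxy-4β-[(triethylsilyl)oxy]dauca-5,8-diene
Conditions: toluene (degassed, 0.02 M), 2,6-lutidine (5 mol %), 120 °C, sealed tube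
Reagents that add atoms: none
Why: Thermal [3,3]-sigmatropic (Cope) rearrangement of the cis-1-alkenyl-2-vinylcyclopropane: in the boat conformer both π bonds (C1=C5 and C9=C10) lie over the three-membered ring, C1–C10 forms as the strained C6–C8 bond breaks, and C5=C6(OMe) and C8=C9 emerge as the two ring alkenes. The closest known reaction type is the cis-divinylcyclopropane to cyclohepta-1,4-diene rearrangement used to build hydroazulenes with an angular methyl group, including cyclopropanes made from carbene complexes. Ring B closes by this sigmatropic ring expansion (three-membered ring traded for seven-membered ring, both ring alkenes necessarily cis), not by an end-to-end cyclisation, so no medium-ring entropy cost arises. The one new stereocenter, quaternary C1, is controlled by the C2 silyloxy group next to it: C10 must bond to the α face of C1, anti to OTBS, and the (6S,8R)-cyclopropane is the epimer whose boat conformer presents C10 to that face. The step needs this facial selectivity and a cis cyclopropane; the C6–C8 bond carries methoxy and alkenyl on one carbon and vinyl on the other, so it should homolyse reversibly at the reaction temperature and feed the trans and the mismatched cis epimers into the favoured boat. The fully substituted C1 terminus with its inward-pointing methyl group raises the barrier, which is why 120 °C is planned and why 14 can be handled at room temperature.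

Step 11
Reactants: 15 methoxy diene
Product: 17 2β-[(tert-butyldimethylsilyl)oxy]-4β-hydroxydauc-8-en-6-one, via 4β-triethylsilyloxy ketone 16 (not isolated)
Conditions: (CO2H)2, THF/H2O, 0 °C to rt; then pyridine, HF·pyridine, 0 °C
Reagents that add atoms: water, O
Why: Enol ether hydrolysis under mild carboxylic acid catalysis (as for 1-methoxycyclohexa-1,4-dienes) keeps C8=C9 out of conjugation, C5 is set by kinetic protonation on the α face away from the two silyloxy groups that roof the β face (trans ring fusion), and buffered fluoride then removes the more labile triethylsilyl ether while the hindered tert-butyldimethylsilyl ether stays.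

Step 12
Reactants: 17 β-hydroxy ketone
Product: 18 2β-[(tert-butyldimethylsilyl)oxy]dauc-8-ene-4β,6α-diol
Conditions: Me4NBH(OAc)3, MeCN/AcOH (1:1), −25 °C
Reagents that add atoms: none
Why: Hydroxyl-directed (Evans–Saksena) reduction, in which the C4 β-hydroxyl exchanges onto boron and delivers hydride intramolecularly to the β face of the C6 ketone through a six-membered transition state, so the new hydroxyl is 6α and anti to the C4 hydroxyl, whereas an external hydride would be expected to attack the more open α face.

Step 13
Reactants: 18 diol; 19 4-methoxybenzoyl chloride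
Product: 20 2β-[(tert-butyldimethylsilyl)oxy]-4β-hydroxydauc-8-en-6α-yl 4-methoxybenzoate
Conditions: DMAP, Et3N, CH2Cl2, 0 °C to rt
Reagents that add atoms: none
Why: DMAP-catalysed acylation esterifies the only secondary hydroxyl, since the tertiary C4 hydroxyl does not react under these conditions.

Step 14
Reactants: 20 silyl ether 4-methoxybenzoate
Product: 21 2β,4β-dihydroxydauc-8-en-6α-yl 4-methoxybenzoate
Conditions: HF·pyridine, pyridine, THF, 0 °C to rt
Reagents that add atoms: none
Why: Fluoride-mediated desilylation under buffered, near-neutral conditions frees the C2 hydroxyl without acyl migration or ester cleavage.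

Step 15
Reactants: 21 diol 4-methoxybenzoate; 22 angelic acid
Product: 24 CNP0204191.1 [(1R,2R,4R,5S,6S)-2β-angeloyloxy-4β-hydroxydauc-8-en-6α-yl 4-methoxybenzoate], via angelic 2,4,6-trichlorobenzoic anhydride 23 (not isolated)
Conditions: 2,4,6-Cl3C6H2COCl, Et3N, toluene, rt; then 21, 80 °C
Reagents that add atoms: none
Why: Yamaguchi-type esterification through the mixed anhydride without a nucleophilic catalyst acylates the secondary C2 hydroxyl (the tertiary C4 hydroxyl stays free) and avoids the base- and DMAP-induced Z to E isomerisation that turns angelates into tiglates.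

Compound list
1 | (R)-4-[(tert-butyldimethylsilyl)oxy]cyclopent-2-en-1-one | CC(C)(C)[Si](C)(C)O[C@@H]1CC(=O)C=C1 | starting material
2 | (3R,4R)-4-[(tert-butyldimethylsilyl)oxy]-3-methyl-1-[(trimethylsilyl)oxy]cyclopent-1-ene (methyl trans to OTBS) | CC(C)(C)[Si](C)(C)O[C@@H]1CC(O[Si](C)(C)C)=C[C@H]1C | intermediate
3 | (R)-4-[(tert-butyldimethylsilyl)oxy]-3-methylcyclopent-2-en-1-one | CC(C)(C)[Si](C)(C)O[C@@H]1CC(=O)C=C1C | intermediate
4 | (4R)-2,3-dibromo-4-[(tert-butyldimethylsilyl)oxy]-3-methylcyclopentan-1-one (anti-dibromide, configuration at C2/C3 not fixed) | CC(C)(C)[Si](C)(C)O[C@@H]1CC(=O)C(Br)C1(C)Br | intermediate (not isolated)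
5 | (R)-2-bromo-4-[(tert-butyldimethylsilyl)oxy]-3-methylcyclopent-2-en-1-one | CC(C)(C)[Si](C)(C)O[C@@H]1CC(=O)C(Br)=C1C | intermediate
6 | (1R,4R)-2-bromo-4-[(tert-butyldimethylsilyl)oxy]-3-methyl-1-(propan-2-yl)cyclopent-2-en-1-ol (OH cis to OTBS) | CC(C)(C)[Si](C)(C)O[C@@H]1C[C@@](O)(C(C)C)C(Br)=C1C | intermediate
7 | (1R,4R)-2-bromo-4-[(tert-butyldimethylsilyl)oxy]-3-methyl-1-(propan-2-yl)-1-[(triethylsilyl)oxy]cyclopent-2-ene | CC(C)(C)[Si](C)(C)O[C@@H]1C[C@@](O[Si](CC)(CC)CC)(C(C)C)C(Br)=C1C | intermediate
8 | C5 alkenyllithium from 7 | CC(C)(C)[Si](C)(C)O[C@@H]1C[C@@](O[Si](CC)(CC)CC)(C(C)C)C([Li])=C1C | intermediate (not isolated)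
9 | lithium acyl(pentacarbonyl)chromate from 8 | [Li+].CC(C)(C)[Si](C)(C)O[C@@H]1C[C@@](O[Si](CC)(CC)CC)(C(C)C)C(C([O-])=[Cr])=C1C.[C-]#[O+].[C-]#[O+].[C-]#[O+].[C-]#[O+].[C-]#[O+] | intermediate (not isolated)
10 | pentacarbonyl[methoxy(ring A alkenyl)carbene]chromium | CC(C)(C)[Si](C)(C)O[C@@H]1C[C@@](O[Si](CC)(CC)CC)(C(C)C)C(C(OC)=[Cr])=C1C.[C-]#[O+].[C-]#[O+].[C-]#[O+].[C-]#[O+].[C-]#[O+] | intermediate
11 | methyl methacrylate | C=C(C)C(=O)OC | starting material
12 | methyl (6R,8S)-2-methoxy-1-methyl-2-(ring A alkenyl)cyclopropane-1-carboxylate (alkenyl and CO2Me cis) | CC(C)(C)[Si](C)(C)O[C@@H]1C[C@@](O[Si](CC)(CC)CC)(C(C)C)C([C@]2(OC)C[C@]2(C)C(=O)OC)=C1C | intermediate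
13 | (6R,8S)-2-methoxy-1-methyl-2-(ring A alkenyl)cyclopropane-1-carbaldehyde | CC(C)(C)[Si](C)(C)O[C@@H]1C[C@@](O[Si](CC)(CC)CC)(C(C)C)C([C@]2(OC)C[C@]2(C)C=O)=C1C | intermediate
14 | ring A cyclopentene with the (6S,8R)-cis-1-methoxy-2-methyl-2-vinylcyclopropyl group at C5, 2β-OTBS, 4β-OTES (key-step precursor) | CC(C)(C)[Si](C)(C)O[C@@H]1C[C@@](O[Si](CC)(CC)CC)(C(C)C)C([C@]2(OC)C[C@]2(C)C=C)=C1C | intermediate
15 | (1R,2R,4R)-2β-[(tert-butyldimethylsilyl)oxy]-6-methoxy-4β-[(triethylsilyl)oxy]dauca-5,8-diene (key-step product) | CC(C)(C)[Si](C)(C)O[C@@H]1C[C@@](O[Si](CC)(CC)CC)(C(C)C)C2=C(OC)CC(C)=CC[C@]21C | intermediate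
16 | 2β-[(tert-butyldimethylsilyl)oxy]-4β-[(triethylsilyl)oxy]dauc-8-en-6-one (H5 α) | CC(C)(C)[Si](C)(C)O[C@@H]1C[C@@](O[Si](CC)(CC)CC)(C(C)C)[C@@H]2C(=O)CC(C)=CC[C@]21C | intermediate (not isolated)
17 | 2β-[(tert-butyldimethylsilyl)oxy]-4β-hydroxydauc-8-en-6-one (H5 α) | CC(C)(C)[Si](C)(C)O[C@@H]1C[C@@](O)(C(C)C)[C@@H]2C(=O)CC(C)=CC[C@]21C | intermediate
18 | 2β-[(tert-butyldimethylsilyl)oxy]dauc-8-ene-4β,6α-diol | CC(C)(C)[Si](C)(C)O[C@@H]1C[C@@](O)(C(C)C)[C@@H]2[C@@H](O)CC(C)=CC[C@]21C | intermediate
19 | 4-methoxybenzoyl chloride | COc1ccc(cc1)C(Cl)=O | starting material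
20 | 2β-[(tert-butyldimethylsilyl)oxy]-4β-hydroxydauc-8-en-6α-yl 4-methoxybenzoate | CC(C)(C)[Si](C)(C)O[C@@H]1C[C@@](O)(C(C)C)[C@@H]2[C@@H](OC(=O)c3ccc(OC)cc3)CC(C)=CC[C@]21C | intermediate
21 | 2β,4β-dihydroxydauc-8-en-6α-yl 4-methoxybenzoate | O[C@@H]1C[C@@](O)(C(C)C)[C@@H]2[C@@H](OC(=O)c3ccc(OC)cc3)CC(C)=CC[C@]21C | intermediate
22 | angelic acid, (Z)-2-methylbut-2-enoic acid | C/C=C(/C)C(=O)O | starting material
23 | angelic 2,4,6-trichlorobenzoic anhydride | C/C=C(/C)C(=O)OC(=O)c1c(Cl)cc(Cl)cc1Cl | intermediate (not isolated)
24 | CNP0204191.1, (1R,2R,4R,5S,6S)-2β-angeloyloxy-4β-hydroxydauc-8-en-6α-yl 4-methoxybenzoate | C/C=C(/C)C(=O)O[C@@H]1C[C@@](O)(C(C)C)[C@@H]2[C@@H](OC(=O)c3ccc(OC)cc3)CC(C)=CC[C@]21C | target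

Total step count: 15. Longest linear sequence: 15 steps (1 to 24).

Steps most likely to fail

Step 10. C10 may bond to the C1 face syn to the C2 silyloxy group if the mismatched cis epimer rearranges before it epimerises, and trans epimers may drain into 1,3-shift or hydrogen-shift products instead of isomerising. The fallback replaces acyclic stereocontrol by a bridged substrate; it sets out from 14 and comes back at 17. Bu4NF in THF removes both silyl groups from 14 to give the cyclopropyl diol F1. t-Bu2Si(OTf)2 with 2,6-lutidine ties the cis-2,4-diol into the di-tert-butylsilylene-bridged divinylcyclopropane F2, a 2,4-dioxa-3-silabicyclo[3.2.1]octene in which the O–Si–O bridge roofs the β face of C1=C5 and the isopropyl group is pulled off the α face. Thermolysis as in step 10 should then give the silylene-bridged methoxy diene F3 by attack on the exo (α) face only. Oxalic acid hydrolysis gives the silylene-bridged ketone F4, HF·pyridine gives the 2β,4β-dihydroxy ketone F5, and TBSCl with imidazole silylates only the secondary C2 hydroxyl, which is 17.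

Step 7. Alkene uptake at the congested carbene carbon may be outrun by thermal decay of the complex or by a formal [3+2] pathway, and methacrylate may polymerise. The fallback cyclopropanates a diene directly with a more labile carbene complex; it sets out from 7 and comes back at 14, so that 12 and 13 are not needed. Bromine–lithium exchange on 7 gives 8 as before, which is added to Mo(CO)6 to give the lithium acyl(pentacarbonyl)molybdate F6. Me3OBF4 converts this into the molybdenum methoxycarbene complex F7, which loses CO at lower temperature than 10. Warming F7 with excess isoprene (THF, 60 °C) should cyclopropanate the diene and give 14; the regioisomer that arises from the unsubstituted double bond of isoprene would have to be separated.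

Step 11. The proton may enter C5 from the β face (cis ring fusion), or C8=C9 may drift into conjugation with the ketone if the acid is too strong. Equilibration of the ketone is not an option because enolisation toward C7 moves the double bond. The fallback changes the substrate so that only one face of C5 is open; it sets out from 15 and comes back at 17. Bu4NF removes both silyl groups from 15 to give the dihydroxy methoxy diene F8. t-Bu2Si(OTf)2 with 2,6-lutidine converts F8 into the silylene-bridged methoxy diene F3 already described, in which the β face of C5 is closed by the bridge. Oxalic acid hydrolysis then gives F4 with H5 α, HF·pyridine gives F5, and TBSCl with imidazole gives 17.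

Further compounds
F1 | step 10 | cyclopropyl diol: 14 without both silyl groups | O[C@@H]1C[C@@](O)(C(C)C)C([C@]2(OC)C[C@]2(C)C=C)=C1C
F2 | step 10 | 2,4-O-(di-tert-butylsilylene)-bridged divinylcyclopropane | CC(C)(C)[Si]3(C(C)(C)C)O[C@@H]1C[C@@](O3)(C(C)C)C([C@]2(OC)C[C@]2(C)C=C)=C1C
F3 | step 10 | 2,4-O-(di-tert-butylsilylene)-6-methoxydauca-5,8-diene | CC(C)(C)[Si]3(C(C)(C)C)O[C@@H]1C[C@@](O3)(C(C)C)C2=C(OC)CC(C)=CC[C@]21C
F4 | step 10 | 2,4-O-(di-tert-butylsilylene)dauc-8-en-6-one (H5 α) | CC(C)(C)[Si]3(C(C)(C)C)O[C@@H]1C[C@@](O3)(C(C)C)[C@@H]2C(=O)CC(C)=CC[C@]21C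
F5 | step 10 | 2β,4β-dihydroxydauc-8-en-6-one (H5 α) | O[C@@H]1C[C@@](O)(C(C)C)[C@@H]2C(=O)CC(C)=CC[C@]21C
F6 | step 7 | lithium acyl(pentacarbonyl)molybdate from 8 | [Li+].CC(C)(C)[Si](C)(C)O[C@@H]1C[C@@](O[Si](CC)(CC)CC)(C(C)C)C(C([O-])=[Mo])=C1C.[C-]#[O+].[C-]#[O+].[C-]#[O+].[C-]#[O+].[C-]#[O+]
F7 | step 7 | pentacarbonyl[methoxy(ring A alkenyl)carbene]molybdenum | CC(C)(C)[Si](C)(C)O[C@@H]1C[C@@](O[Si](CC)(CC)CC)(C(C)C)C(C(OC)=[Mo])=C1C.[C-]#[O+].[C-]#[O+].[C-]#[O+].[C-]#[O+].[C-]#[O+]
F8 | step 11 | 6-methoxydauca-5,8-diene-2β,4β-diol | O[C@@H]1C[C@@](O)(C(C)C)C2=C(OC)CC(C)=CC[C@]21C
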